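**Retrosynthetic overview**

1. The target is cut last at the ester C–O and ketal C–O bonds of the spiro carbon of ring A, giving a cage β-hydroxy acid and 7-hydroxy-2,2-dimethyl-6-prenyl-2H-chromene-5,8-dione (acylation, then oxa-Michael closure of the 1,3-dioxin-4-one).
2. The strategy rests on the bicyclo[2.2.2]octene of the cage: its O-bearing bridgehead carbon, the ring sp2 carbon that holds the lactone carbonyl and the olefinic CH are a 3-hydroxy-2-alkylidene ester, the aldol adduct of an α-metallated acrylate and a ketone. Breaking the bond between that sp2 carbon and the bridgehead leaves a 6-oxabicyclo[3.2.1]octane-4,8-dione with an alkynoate and a silyloxy group on C3 (copper hydride reductive aldol in the forward sense).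
3. The C3 centre is built on the oxabicyclic dione by enolate hydroxylation, enediol silyl ether formation, alkynylation on the face of the C8 bridge and carboxylation.
4. The dione comes from 5,5-dimethyl-2-prenyloxolan-3-one (from diacetone alcohol and prenyl bromide) by enamine α,α'-annulation with acryloyl chloride, then resolution; the quinone comes from 1,2,3,5-tetramethoxybenzene, prenyl bromide and prenal.
5. Ring order: oxolanone, carbocycle of the oxabicyclo[3.2.1]octane, bicyclo[2.2.2]octene (key step), 2H-chromene in a side branch, spiro dioxinone last.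

Key step: step 12

Assumption: the spiro ketal carbon and the neighbouring CH(prenyl) of ring A in the target are taken to be the thermodynamically preferred arrangement of a reversible oxa-Michael addition (prenyl trans to the ketal ether oxygen).

**Route**

Step 1
Reactants: 1 diacetone alcohol (4-hydroxy-4-methylpentan-2-one)
Product: 2 4-methyl-4-(trimethylsilyloxy)pentan-2-one
Conditions: Me3SiCl, imidazole, DMF, 0 °C → rt
Reagents that add atoms: chlorotrimethylsilane, C[Si](C)(C)Cl
Why: Imidazole-mediated O-silylation masks the tertiary hydroxyl, so the ketone can later be enolised on the methyl side without alkoxide-driven retro-aldol cleavage.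

Step 2
Reactants: 2 4-methyl-4-(trimethylsilyloxy)pentan-2-one; 3 prenyl bromide (1-bromo-3-methylbut-2-ene)
Product: 4 2,8-dimethyl-2-(trimethylsilyloxy)non-7-en-4-one
Conditions: LiN(iPr)2, THF, −78 °C; then 3, DMPU, −78 → −20 °C
Reagents that add atoms: none
Why: Kinetic deprotonation takes the methyl group and not the neopentyl-type CH2 next to the silyloxy carbon, and the lithium enolate is alkylated at the primary carbon of the allylic bromide (enolate SN2 alkylation).

Step 3
Reactants: 4 2,8-dimethyl-2-(trimethylsilyloxy)non-7-en-4-one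
Product: 6 5-bromo-2,8-dimethyl-2-(trimethylsilyloxy)non-7-en-4-one (racemic), via silyl enol ether 5 (not isolated)
Conditions: LiN(SiMe3)2, Me3SiCl, THF, −78 °C; then N-bromosuccinimide, −78 → 0 °C
Reagents that add atoms: N-bromosuccinimide, O=C1CCC(=O)N1Br; chlorotrimethylsilane, C[Si](C)(C)Cl (its silicon stays only in 5)
Why: Kinetic enolisation again avoids the hindered C3 methylene, and the resulting trimethylsilyl enol ether is brominated at C5 far faster than the trisubstituted alkene reacts (α-bromination of a silyl enol ether).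

Step 4
Reactants: 6 5-bromo-2,8-dimethyl-2-(trimethylsilyloxy)non-7-en-4-one
Product: 7 5,5-dimethyl-2-(3-methylbut-2-enyl)oxolan-3-one (racemic)
Conditions: Bu4NF, THF, −20 → 0 °C
Reagents that add atoms: none
Why: Fluoride frees the tertiary alkoxide, which displaces the neighbouring α-keto bromide in a fast 5-exo-tet intramolecular Williamson etherification that should outrun retro-aldol cleavage.

Step 5
Reactants: 7 5,5-dimethyl-2-(3-methylbut-2-enyl)oxolan-3-one
Product: 8 1-[5,5-dimethyl-2-(3-methylbut-2-enyl)-2,5-dihydrofuran-3-yl]pyrrolidine (racemic)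
Conditions: pyrrolidine, TsOH·H2O (cat.), toluene, reflux, Dean–Stark
Reagents that add atoms: pyrrolidine, C1CCNC1
Why: Azeotropic condensation (Stork enamine formation) should give the less substituted C3=C4 enamine, because the C2=C3 isomer would place the prenyl group in allylic strain with the pyrrolidine ring.

Step 6
Reactants: 8 1-[5,5-dimethyl-2-(3-methylbut-2-enyl)-2,5-dihydrofuran-3-yl]pyrrolidine; 9 acryloyl chloride
Product: 11 rac-7,7-dimethyl-5-(3-methylbut-2-enyl)-6-oxabicyclo[3.2.1]octane-4,8-dione, via bridged iminium chloride 10 (not isolated)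
Conditions: 9, MeCN, reflux; then H2O, NaOAc/AcOH buffer, rt
Reagents that add atoms: water, O
Why: In the enamine α,α'-annulation with acryloyl chloride the enamine β carbon (oxolane C4) takes the CH2 terminus and the regenerated enamine is acylated at the prenyl-bearing C2, so the new ketone sits next to the quaternary bridgehead, and the three-carbon bridge can only close cis, which fixes the relative configuration of the two bridgeheads.

Step 7
Reactants: 11 rac-7,7-dimethyl-5-(3-methylbut-2-enyl)-6-oxabicyclo[3.2.1]octane-4,8-dione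
Product: 12 (1S,5S)-7,7-dimethyl-5-(3-methylbut-2-enyl)-6-oxabicyclo[3.2.1]octane-4,8-dione
Conditions: preparative SFC, amylose tris(3,5-dimethylphenylcarbamate) phase, CO2/iPrOH, 35 °C
Reagents that add atoms: none
Why: The dione has no handle for salt formation and its bridgeheads cannot epimerise, so resolution of the racemate by chromatography on a chiral stationary phase is the dependable way to the (1S,5S) antipode, whose assignment is to be secured by X-ray analysis of a crystalline hydrazone before scale-up.

Step 8
Reactants: 12 (1S,5S)-dione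
Product: 13 3-hydroxy-7,7-dimethyl-5-(3-methylbut-2-enyl)-6-oxabicyclo[3.2.1]octane-4,8-dione (hydroxyl syn to the C8 bridge)
Conditions: KN(SiMe3)2, THF, −78 °C; then 2-(phenylsulfonyl)-3-phenyloxaziridine; aq. NH4Cl
Reagents that add atoms: 2-(phenylsulfonyl)-3-phenyloxaziridine, O=S(=O)(c1ccccc1)N1OC1c1ccccc1
Why: C3 is the only enolisable carbon (C5 is quaternary, C1 is a bridgehead), and oxaziridine hydroxylation of the potassium enolate (Davis oxidation) delivers oxygen from the open face syn to C8; this centre is planarised again in step 9.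

Step 9
Reactants: 13 3-hydroxy dione
Product: 15 7,7-dimethyl-5-(3-methylbut-2-enyl)-3,4-bis(triethylsilyloxy)-6-oxabicyclo[3.2.1]oct-3-en-8-one, via 3-silyloxy ketone 14 (not isolated)
Conditions: Et3SiOTf, Et3N, CH2Cl2, 0 °C → rt
Reagents that add atoms: triethylsilyl triflate, CC[Si](CC)(CC)OS(=O)(=O)C(F)(F)F
Why: O-silylation of the ketol and then soft enolisation of the silyl-activated C4 ketone (silyl triflate with amine) gives the enediol bis(silyl ether) under thermodynamic conditions, so the shielded C3–H is removed without a bulky strong base and the C3 oxygen is already protected.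

Step 10
Reactants: 15 enediol bis(triethylsilyl) ether
Product: 16 3-ethynyl-7,7-dimethyl-5-(3-methylbut-2-enyl)-3-(triethylsilyloxy)-6-oxabicyclo[3.2.1]octane-4,8-dione (ethynyl syn to the C8 bridge, silyloxy toward C7)
Conditions: TMS-EBX, Bu4NF, THF, −78 → −40 °C; aq. NH4Cl
Reagents that add atoms: 1-[(trimethylsilyl)ethynyl]-1,2-benziodoxol-3(1H)-one (TMS-EBX), C[Si](C)(C)C#CI1OC(=O)c2ccccc12
Why: Fluoride unmasks the enolate and the ethynyl trivalent iodine reagent, the enolate reacts at C3 because C4 is flanked by the quaternary C5, and it is alkynylated from the open face syn to C8, away from the endo methyl on C7 (electrophilic α-alkynylation of a ketone enolate with an alkynyl benziodoxolone), which sets C3 with the ethynyl group on the C8 side.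

Step 11
Reactants: 16 3-ethynyl ketone
Product: 17 2-(trimethylsilyl)ethyl 3-[(1S,5R)-7,7-dimethyl-5-(3-methylbut-2-enyl)-4,8-dioxo-3-(triethylsilyloxy)-6-oxabicyclo[3.2.1]octan-3-yl]prop-2-ynoate (alkynoate syn to C8)
Conditions: LiN(SiMe3)2, THF, −78 °C; then ClCO2CH2CH2SiMe3, −78 → −40 °C
Reagents that add atoms: 2-(trimethylsilyl)ethyl chloroformate, C[Si](C)(C)CCOC(=O)Cl
Why: Both ketones are now non-enolisable, so the amide base removes only the acetylenic proton and the lithium acetylide is acylated by the chloroformate (C-carboxylation of a terminal alkyne) faster than it adds to the two hindered ketones.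

Step 12
Reactants: 17 alkynoate
Product: 18 2-(trimethylsilyl)ethyl 7-hydroxy-5,5-dimethyl-3-(3-methylbut-2-enyl)-2-oxo-1-(triethylsilyloxy)-4-oxatricyclo[4.3.1.0(3,7)]dec-8-ene-8-carboxylate
Conditions: [(Ph3P)CuH]6 (0.2 equiv, 1.2 hydride), toluene, −40 → −20 °C; aq. NH4Cl
Reagents that add atoms: none
Why: The monovalent copper hydride transfers hydrogen to the alkyne carbon bonded to C3 (the ester β position) and leaves a copper allenolate, whose ester α carbon then bonds to the C8 carbonyl carbon of the one-atom bridge; this is the copper hydride reductive aldol cyclisation known for alkynones and alkynoates tethered to ketones. The closure is a 6-(enolexo)-exo-trig aldol that converts the carbocycle of the oxabicyclo[3.2.1]octane into the bicyclo[2.2.2]octene, and since both ring bonds must be cis on the new double bond only the endocyclic trisubstituted acrylate can result. The new bridgehead carbinol centre is set by the tether, because the allenolate hangs from C3 on the side of the three-carbon bridge and can reach only that face of the C8 carbonyl. The C3 silyloxy group would be axial in the chair and pressed against the endo methyl on C7, which biases the carbocycle toward the boat that holds the alkyne over C8. The step needs 1,4- over 1,2-reduction (soft copper hydride, low temperature, no silane), attack on C8 and not C4 (which would give a four-membered ring), and no second reduction of the hindered product acrylate (about one hydride equivalent); the prenyl alkene and both silyl groups are inert.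

Step 13
Reactants: 18 cage ester
Product: 19 1,7-dihydroxy-5,5-dimethyl-3-(3-methylbut-2-enyl)-2-oxo-4-oxatricyclo[4.3.1.0(3,7)]dec-8-ene-8-carboxylic acid
Conditions: (Me2N)3S+ Me3SiF2− (TASF), DMF, H2O (5 equiv), 0 °C → rt; cold 0.1 M HCl work-up
Reagents that add atoms: none
Why: Fluoride attacks silicon in both groups, fragmenting the 2-(trimethylsilyl)ethyl ester to carboxylate, ethene and Me3SiF and cleaving the tertiary silyl ether, so the hindered acrylic ester is unmasked without hydroxide (fluoride-induced β-elimination of a silylethyl ester).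

Step 14
Reactants: 20 1,2,3,5-tetramethoxybenzene; 3 prenyl bromide
Product: 21 1,2,3,5-tetramethoxy-4-(3-methylbut-2-enyl)benzene
Conditions: n-BuLi, TMEDA, THF, 0 °C; then CuI (10 mol %), 3, −78 °C → rt
Reagents that add atoms: none
Why: Directed ortho-lithiation takes the ring position flanked by two methoxy groups, and copper-catalysed coupling of the aryllithium with the allylic bromide gives the linear prenyl arene (SN2 allylation of an arylcopper species).

Step 15
Reactants: 21 prenyl tetramethoxybenzene
Product: 22 2,6-dimethoxy-3-(3-methylbut-2-enyl)-1,4-benzoquinone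
Conditions: (NH4)2Ce(NO3)6, MeCN/H2O, 0 °C
Reagents that add atoms: water, O
Why: Oxidative demethylation of the para-dimethoxy pair by tetravalent cerium gives the para-quinone with carbonyl oxygens taken from water, a transformation that prenyl side chains are known to survive.

Step 16
Reactants: 22 dimethoxy quinone
Product: 24 2,6-dihydroxy-3-(3-methylbut-2-enyl)-1,4-benzoquinone, via monomethoxy hydroxyquinone 23 (not isolated)
Conditions: NaOH (2 M), MeOH/H2O, N2, 0 °C → rt; then cold 1 M HCl to pH 3
Reagents that add atoms: sodium hydroxide, [Na+].[OH-]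
Why: Both methoxy groups are vinylogous esters and are exchanged for hydroxide by addition–elimination at the ring carbon (vinylogous ester saponification), the unhindered one next to the ring CH first and the second more slowly because the first product is an anion.

Step 17
Reactants: 24 dihydroxy quinone; 25 prenal (3-methylbut-2-enal)
Product: 27 7-hydroxy-2,2-dimethyl-6-(3-methylbut-2-enyl)-2H-chromene-5,8-dione, via quinone-methide oxatriene 26 (not isolated)
Conditions: ethylenediammonium diacetate (10 mol %), CH2Cl2, rt → 40 °C
Reagents that add atoms: none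
Why: The only free ring CH lies between a hydroxyl and a carbonyl and condenses with the enal (Knoevenagel), and the oxatriene closes by reversible oxa-6π electrocyclisation onto the former hydroxyl oxygen to give the 2,2-dimethyl-2H-chromene of the more stable para-quinone (formal [3+3] annulation of a hydroxyquinone with an enal).

Step 18
Reactants: 19 cage hydroxy acid; 27 hydroxyquinone
Product: 29 CNP0222516.1 (target), via acyloxyquinone 28 (not isolated)
Conditions: DCC, DMAP (10 mol %), CH2Cl2, −20 → 0 °C; then Et3N (0.2 equiv), 0 °C → rt; AcOH quench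
Reagents that add atoms: none
Why: Carbodiimide acylation (Steglich-type) of the acidic quinone hydroxyl gives the 7-acyloxy para-quinone, whose acyloxy-bearing carbon is the β carbon of the C5 enone; the bridgehead tertiary alcohol adds there in a 6-exo-trig oxa-Michael reaction that closes the 1,3-dioxin-4-one and creates the spiro ketal carbon, and C-protonation of the enolate gives the CH(prenyl) centre; since the addition is reversible and that CH is epimerisable, both centres should settle under thermodynamic control with the prenyl group trans to the ketal ether oxygen, as in the target.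

**Compound list**

1 | diacetone alcohol (4-hydroxy-4-methylpentan-2-one) | CC(=O)CC(C)(C)O | starting material
2 | 4-methyl-4-(trimethylsilyloxy)pentan-2-one | CC(=O)CC(C)(C)O[Si](C)(C)C | intermediate
3 | prenyl bromide | CC(C)=CCBr | starting material
4 | 2,8-dimethyl-2-(trimethylsilyloxy)non-7-en-4-one | CC(C)=CCCC(=O)CC(C)(C)O[Si](C)(C)C | intermediate
5 | 2,8-dimethyl-2,4-bis(trimethylsilyloxy)nona-4,7-diene | CC(C)=CCC=C(O[Si](C)(C)C)CC(C)(C)O[Si](C)(C)C | intermediate
6 | 5-bromo-2,8-dimethyl-2-(trimethylsilyloxy)non-7-en-4-one (racemic) | CC(C)=CCC(Br)C(=O)CC(C)(C)O[Si](C)(C)C | intermediate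
7 | 5,5-dimethyl-2-(3-methylbut-2-enyl)oxolan-3-one (racemic) | CC(C)=CCC1OC(C)(C)CC1=O | intermediate
8 | 1-[5,5-dimethyl-2-(3-methylbut-2-enyl)-2,5-dihydrofuran-3-yl]pyrrolidine (racemic) | CC(C)=CCC1OC(C)(C)C=C1N1CCCC1 | intermediate
9 | acryloyl chloride | C=CC(=O)Cl | starting material
10 | 1-[7,7-dimethyl-5-(3-methylbut-2-enyl)-4-oxo-6-oxabicyclo[3.2.1]octan-8-ylidene]pyrrolidinium chloride (racemic) | O=C1CCC2C(C)(C)OC1(CC=C(C)C)C2=[N+]1CCCC1.[Cl-] | intermediate
11 | rac-7,7-dimethyl-5-(3-methylbut-2-enyl)-6-oxabicyclo[3.2.1]octane-4,8-dione (bridgeheads cis by constraint) | O=C1CCC2C(C)(C)OC1(CC=C(C)C)C2=O | intermediate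
12 | (1S,5S)-7,7-dimethyl-5-(3-methylbut-2-enyl)-6-oxabicyclo[3.2.1]octane-4,8-dione | C1C[C@H]2C(C)(C)O[C@@](CC=C(C)C)(C1=O)C2=O | intermediate
13 | 3-hydroxy derivative of 12, hydroxyl syn to the C8 bridge | O[C@@H]1C[C@H]2C(C)(C)O[C@@](CC=C(C)C)(C1=O)C2=O | intermediate
14 | 3-(triethylsilyloxy) derivative of 12, silyloxy syn to the C8 bridge | CC[Si](CC)(CC)O[C@@H]1C[C@H]2C(C)(C)O[C@@](CC=C(C)C)(C1=O)C2=O | intermediate
15 | 7,7-dimethyl-5-(3-methylbut-2-enyl)-3,4-bis(triethylsilyloxy)-6-oxabicyclo[3.2.1]oct-3-en-8-one | C=1(O[Si](CC)(CC)CC)C[C@H]2C(C)(C)O[C@@](CC=C(C)C)(C=1O[Si](CC)(CC)CC)C2=O | intermediate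
16 | 3-ethynyl-7,7-dimethyl-5-(3-methylbut-2-enyl)-3-(triethylsilyloxy)-6-oxabicyclo[3.2.1]octane-4,8-dione, ethynyl syn to C8 | C#C[C@]1(O[Si](CC)(CC)CC)C[C@H]2C(C)(C)O[C@@](CC=C(C)C)(C1=O)C2=O | intermediate
17 | 2-(trimethylsilyl)ethyl 3-[7,7-dimethyl-5-(3-methylbut-2-enyl)-4,8-dioxo-3-(triethylsilyloxy)-6-oxabicyclo[3.2.1]octan-3-yl]prop-2-ynoate, alkynoate syn to C8 | C[Si](C)(C)CCOC(=O)C#C[C@]1(O[Si](CC)(CC)CC)C[C@H]2C(C)(C)O[C@@](CC=C(C)C)(C1=O)C2=O | intermediate
18 | 2-(trimethylsilyl)ethyl 7-hydroxy-5,5-dimethyl-3-(3-methylbut-2-enyl)-2-oxo-1-(triethylsilyloxy)-4-oxatricyclo[4.3.1.0(3,7)]dec-8-ene-8-carboxylate | C[Si](C)(C)CCOC(=O)C1=C[C@]3(O[Si](CC)(CC)CC)C[C@H]4C(C)(C)O[C@@](CC=C(C)C)(C3=O)[C@@]14O | intermediate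
19 | 1,7-dihydroxy-5,5-dimethyl-3-(3-methylbut-2-enyl)-2-oxo-4-oxatricyclo[4.3.1.0(3,7)]dec-8-ene-8-carboxylic acid | OC(=O)C1=C[C@]3(O)C[C@H]4C(C)(C)O[C@@](CC=C(C)C)(C3=O)[C@@]14O | intermediate
20 | 1,2,3,5-tetramethoxybenzene | COc1cc(OC)cc(OC)c1OC | starting material
21 | 1,2,3,5-tetramethoxy-4-(3-methylbut-2-enyl)benzene | COc1cc(OC)c(CC=C(C)C)c(OC)c1OC | intermediate
22 | 2,6-dimethoxy-3-(3-methylbut-2-enyl)-1,4-benzoquinone | COC1=CC(=O)C(CC=C(C)C)=C(OC)C1=O | intermediate
23 | 2-hydroxy-6-methoxy-5-(3-methylbut-2-enyl)-1,4-benzoquinone | COC1=C(CC=C(C)C)C(=O)C=C(O)C1=O | intermediate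
24 | 2,6-dihydroxy-3-(3-methylbut-2-enyl)-1,4-benzoquinone | OC1=CC(=O)C(CC=C(C)C)=C(O)C1=O | intermediate
25 | prenal (3-methylbut-2-enal) | CC(C)=CC=O | starting material
26 | 5-hydroxy-6-(3-methylbut-2-enyl)-3-(3-methylbut-2-enylidene)cyclohex-5-ene-1,2,4-trione | CC(C)=CC=C1C(=O)C(CC=C(C)C)=C(O)C(=O)C1=O | intermediate
27 | 7-hydroxy-2,2-dimethyl-6-(3-methylbut-2-enyl)-2H-chromene-5,8-dione | CC(C)=CCC1=C(O)C(=O)C2=C(C=CC(C)(C)O2)C1=O | intermediate
28 | 2,2-dimethyl-6-(3-methylbut-2-enyl)-5,8-dioxo-2H-chromen-7-yl ester of acid 19 | CC(C)=CCC1=C(OC(=O)C5=C[C@]3(O)C[C@H]4C(C)(C)O[C@@](CC=C(C)C)(C3=O)[C@@]54O)C(=O)C2=C(C=CC(C)(C)O2)C1=O | intermediate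
29 | CNP0222516.1 | CC(C)=CC[C@H]1C(=O)C2=C(OC(C)(C)C=C2)C(=O)[C@@]12OC(=O)C1=C[C@]3(O)C[C@H]4C(C)(C)O[C@@](CC=C(C)C)(C3=O)[C@@]14O2 | target

**Step count and risks**

Total: 18 steps. Longest linear sequence: 14 steps (steps 1 to 13, then 18).

Step 12 (key step). The copper allenolate may be protonated, or the product enoate reduced a second time, before the carbocycle reaches the boat needed for closure; this would give the open-chain enoate or the saturated ester. Fallback: starting from 17, iodide replaces hydride as the conjugate nucleophile in a halo-aldol cyclisation. MgI2 in CH2Cl2 at 0 °C should add iodide to the alkyne carbon on C3 and close the magnesium allenolate onto C8, giving the β-iodo cage ester F1. Hydrodeiodination of the vinylic iodide with Bu3SnH and catalytic Pd(PPh3)4 (zerovalent palladium) then gives 18, where the route is rejoined.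

Step 18. Activation of the hindered acid may be diverted into N-acylurea formation or into acylation at the C5 oxygen of the ortho-quinone tautomer. Under base, the ketal enolate may also expel carboxylate instead of being C-protonated, so that the spiro ring opens or the unwanted spiro epimer persists. Fallback: the polarity of the ester-forming event is reversed. Starting from 27, (COCl)2 with catalytic DMF in CH2Cl2 gives the 7-chloroquinone F2. The caesium carboxylate of 19 (Cs2CO3, DMF, 0 °C) displaces chloride by addition–elimination at the quinone carbon and gives 28 without any activation of the acid. Ring closure is then run with catalytic pyridinium tosylate in CH2Cl2, where carboxylate elimination is not driven, and returns to 29.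

Step 10. The fluoride-generated enolate may be protonated or O-alkynylated, or the C3 oxygen may lose its silyl group before the C–C bond forms. Fallback: a one-carbon electrophile followed by homologation. Starting from 15, Mukaiyama hydroxymethylation (aqueous HCHO, Yb(OTf)3, THF, rt) on the same open face gives the hydroxymethyl ketone F3. Dess–Martin periodinane in CH2Cl2 gives the aldehyde F4. Colvin homologation (Me3SiCHN2, LiN(iPr)2, THF, −78 → 0 °C) then gives 16, where the route is rejoined.

**Further compounds**

F1 | step 12 | 2-(trimethylsilyl)ethyl 7-hydroxy-9-iodo-5,5-dimethyl-3-(3-methylbut-2-enyl)-2-oxo-1-(triethylsilyloxy)-4-oxatricyclo[4.3.1.0(3,7)]dec-8-ene-8-carboxylate | C[Si](C)(C)CCOC(=O)C1=C(I)[C@]3(O[Si](CC)(CC)CC)C[C@H]4C(C)(C)O[C@@](CC=C(C)C)(C3=O)[C@@]14O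
F2 | step 18 | 7-chloro-2,2-dimethyl-6-(3-methylbut-2-enyl)-2H-chromene-5,8-dione | CC(C)=CCC1=C(Cl)C(=O)C2=C(C=CC(C)(C)O2)C1=O
F3 | step 10 | 3-(hydroxymethyl)-7,7-dimethyl-5-(3-methylbut-2-enyl)-3-(triethylsilyloxy)-6-oxabicyclo[3.2.1]octane-4,8-dione, hydroxymethyl syn to C8 | OC[C@]1(O[Si](CC)(CC)CC)C[C@H]2C(C)(C)O[C@@](CC=C(C)C)(C1=O)C2=O
F4 | step 10 | 7,7-dimethyl-5-(3-methylbut-2-enyl)-4,8-dioxo-3-(triethylsilyloxy)-6-oxabicyclo[3.2.1]octane-3-carbaldehyde, formyl syn to C8 | O=C[C@]1(O[Si](CC)(CC)CC)C[C@H]2C(C)(C)O[C@@](CC=C(C)C)(C1=O)C2=O
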